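Ring positions: C1 and C4 are the carbonyl carbons, C2 bears OH, C3 bears CH3, C5 is the inter-ring carbon and C6 carries the chain (primes for ring B). Everything rests on cutting the CH2–CH2 bond of both chains. Because C6 of ring A and C6′ of ring B are both ortho to the C5–C5′ bond, their benzylic carbons lie within bridging distance, and a single SO2 unit links them in a seven-membered ring and acidifies both. Two deprotonation–benzylation cycles in one flask then install the 2-methoxybenzyl and the benzyl group, the order of addition distinguishing two equivalent sites. The precursor is the C2-symmetric hexamethoxy-dimethyl-5,7-dihydrodibenzo[c,e]thiepine 6,6-dioxide.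

Key step: step 10

Assumption: the target SMILES carries no stereodescriptor and has no stereocentre, so the hindered C5–C5′ axis is made and carried as a racemate. Compounds 1, 12 and 13 are catalogue chemicals.

Step 1
Reactants: 1 2,4-dimethoxy-3-methylbenzaldehyde
Product: 3 2,4-dimethoxy-3-methylphenol, via aryl formate 2 (not isolated)
Conditions: 30% aq. H2O2, cat. H2SO4, MeOH, 0 °C to rt
Reagents that add atoms: hydrogen peroxide, OO
Why: Acid-promoted Dakin oxidation, in which the electron-rich aryl group migrates from carbon to oxygen in the perhemiacetal and formate 2 is methanolysed in situ, placing the future C1 oxygen.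

Step 2
Reactants: 3 2,4-dimethoxy-3-methylphenol
Product: 4 2-hydroxy-3,5-dimethoxy-4-methylbenzaldehyde
Conditions: MgCl2, Et3N, (CH2O)n, MeCN, reflux; 1 M HCl work-up
Reagents that add atoms: paraformaldehyde (as formaldehyde), C=O
Why: Casnati–Skattebøl ortho-formylation, in which the magnesium phenoxide delivers formaldehyde only ortho to oxygen and, with C2 blocked, only to C6; the benzylic carbon is thus in place before the biaryl bond exists, which avoids a late halomethylation of a 6,6′-unsubstituted biaryl, where the first benzylic cation could close onto C6′ to give a fluorene.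

Step 3
Reactants: 4 2-hydroxy-3,5-dimethoxy-4-methylbenzaldehyde
Product: 5 2,3,5-trimethoxy-4-methylbenzaldehyde
Conditions: MeI, K2CO3, DMF, rt
Reagents that add atoms: iodomethane, CI
Why: Williamson ether synthesis on the chelated salicylaldehyde phenol, which should run cleanly in a dipolar aprotic solvent without touching the aldehyde.

Step 4
Reactants: 5 2,3,5-trimethoxy-4-methylbenzaldehyde
Product: 6 2-bromo-3,5,6-trimethoxy-4-methylbenzaldehyde
Conditions: NBS, MeCN, rt, dark
Reagents that add atoms: N-bromosuccinimide, O=C1CCC(=O)N1Br
Why: Electrophilic aromatic bromination at the only free ring position, C5, which is ortho to the C4 methoxy and para to the C2 methoxy group, while a polar solvent in the dark suppresses radical attack on the C3 methyl group.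

Step 5
Reactants: 6 2-bromo-3,5,6-trimethoxy-4-methylbenzaldehyde (two molecules)
Product: 7 3,3′,4,4′,6,6′-hexamethoxy-5,5′-dimethylbiphenyl-2,2′-dicarbaldehyde (racemic axis)
Conditions: activated Cu bronze, DMF, 150 °C, Ar
Reagents that add atoms: none
Why: Classical Ullmann homocoupling, for which an aryl bromide flanked by an ortho carbonyl group and an ortho methoxy group is the standard activated substrate class for tetra-ortho-substituted biaryls; the C5–C5′ axis forms as the racemate.

Step 6
Reactants: 7 hexamethoxy-dimethylbiphenyl-2,2′-dicarbaldehyde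
Product: 8 2,2′-bis(hydroxymethyl)-3,3′,4,4′,6,6′-hexamethoxy-5,5′-dimethylbiphenyl
Conditions: NaBH4, THF–MeOH, 0 °C
Reagents that add atoms: none
Why: Hydride reduction of both aromatic aldehydes, with nothing else reducible in the molecule.

Step 7
Reactants: 8 2,2′-bis(hydroxymethyl)biaryl
Product: 9 2,2′-bis(bromomethyl)-3,3′,4,4′,6,6′-hexamethoxy-5,5′-dimethylbiphenyl
Conditions: PBr3, CH2Cl2, 0 °C; used crude
Reagents that add atoms: phosphorus tribromide, BrP(Br)Br
Why: Conversion of benzylic alcohols into bromides through phosphite esters and SN2 displacement, where low temperature and excess bromide should hold back cyclodehydration to the dibenzoxepine.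

Step 8
Reactants: 9 2,2′-bis(bromomethyl)biaryl
Product: 10 1,3,4,8,9,11-hexamethoxy-2,10-dimethyl-5,7-dihydrodibenzo[c,e]thiepine
Conditions: Na2S·9H2O, DMF, slow addition (high dilution), rt
Reagents that add atoms: sodium sulfide, [Na+].[Na+].[S-2]
Why: Double SN2 displacement by sulfide, in which the twisted biaryl holds both CH2Br groups close together so that seven-membered ring closure should outrun oligomerisation.

Step 9
Reactants: 10 hexamethoxy-dimethyl-dihydrodibenzothiepine
Product: 11 1,3,4,8,9,11-hexamethoxy-2,10-dimethyl-5,7-dihydrodibenzo[c,e]thiepine 6,6-dioxide (racemic axis)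
Conditions: mCPBA (2.2 equiv), CH2Cl2, 0 °C to rt
Reagents that add atoms: 3-chloroperbenzoic acid, O=C(OO)c1cccc(Cl)c1
Why: Peracid oxidation of a dialkyl sulfide to the sulfone, which is far faster at sulfur than any attack on the hexasubstituted arenes.

Step 10
Reactants: 11 hexamethoxy-dimethyl-5,7-dihydrodibenzo[c,e]thiepine 6,6-dioxide; 12 2-methoxybenzyl bromide; 13 benzyl bromide
Product: 15 7-benzyl-1,3,4,8,9,11-hexamethoxy-5-(2-methoxybenzyl)-2,10-dimethyl-5,7-dihydrodibenzo[c,e]thiepine 6,6-dioxide (mixture of racemic diastereomers), via monobenzylated sulfone 14 (not isolated)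
Conditions: n-BuLi (1.0 equiv), THF, −78 °C; 12 (1.0 equiv), −78 to −40 °C; recool, n-BuLi (1.05 equiv), −78 °C; 13 (1.2 equiv), −78 to 0 °C; aq. NH4Cl
Reagents that add atoms: none
Why: One equivalent of n-BuLi removes a benzylic α-sulfonyl proton of C2-symmetric 11 (the two CH2 groups are equivalent, so only one constitutional monoanion can form) and the carbanion displaces bromide from 12 by SN2; a second equivalent of base then metalates 14 at the other α carbon and that carbanion is benzylated by 13, so the CH2–CH2 bonds of both chains are made in one flask. The closest known reaction type is the stepwise α,α′-dialkylation of cyclic benzylic sulfones, including bridged biaryl thiepine dioxides. No ring is closed, the existing seven-membered ring serving only to activate the two carbons and keep them distinct. The two new stereocentres are set relative to the fixed biaryl axis by entry of the electrophile on the outer, less shielded face of each carbanion, but their configuration is of no consequence because both carbons become CH2 groups in step 11 and all diastereomers converge. The selectivity that matters is the site of the second metalation: the untouched α′-CH2 is sterically open and keeps a C–H bond aligned for stabilisation by the sulfonyl group, whereas the lone α-H at the substituted carbon is tertiary, is shielded by the new benzyl group and the C1 methoxy group, and occupies the poorly aligned position of the rigid ring. Scrambling of the order of addition is held down by full metalation with exactly one equivalent of base at −78 °C and by the high SN2 rate of benzylic bromides relative to proton transfer between carbon acids.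

Step 11
Reactants: 15 α-(2-methoxybenzyl)-α′-benzyl cyclic sulfone
Product: 16 3,3′,4,4′,6,6′-hexamethoxy-2-[2-(2-methoxyphenyl)ethyl]-5,5′-dimethyl-2′-(2-phenylethyl)biphenyl
Conditions: Raney Ni (W-2, freshly prepared, large excess), H2 (1 atm), EtOH–THF, reflux
Reagents that add atoms: none
Why: Raney-nickel hydrogenolysis of benzylic and cyclic sulfones removes sulfur from both carbons on the metal surface, whereas single-electron reductants such as SmI2 or Mg/MeOH would be expected to stop at the ring-opened benzylic sulfinate; aryl methyl ethers and arenes are inert and both stereocentres vanish.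

Step 12
Reactants: 16 bis(arylethyl)hexamethoxybiphenyl
Product: 17 4,4′-dimethoxy-2-[2-(2-methoxyphenyl)ethyl]-5,5′-dimethyl-2′-(2-phenylethyl)-1,1′-bi(cyclohexa-1,4-dien-1-yl)-3,3′,6,6′-tetraone
Conditions: (NH4)2Ce(NO3)6 (5 equiv), MeCN–H2O, 0 °C
Reagents that add atoms: water, O
Why: Oxidative demethylation by tetravalent cerium, in which each 1,2,4-trimethoxyarene, far easier to oxidise than the pendant anisole and phenyl rings, loses the para-related C1 and C4 methyl ethers to give the 1,4-quinone while the C2 methoxy group stays as a vinylogous ester.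

Step 13
Reactants: 17 bis(methoxyquinone)
Product: 18 CNP0202346.0, 4,4′-dihydroxy-2-[2-(2-methoxyphenyl)ethyl]-5,5′-dimethyl-2′-(2-phenylethyl)-1,1′-bi(cyclohexa-1,4-dien-1-yl)-3,3′,6,6′-tetraone
Conditions: 1 M aq. NaOH, THF–MeOH, 0 °C to rt, Ar; then 1 M HCl
Reagents that add atoms: sodium hydroxide, [Na+].[OH-]
Why: Addition–elimination of hydroxide at C2 and C2′ (saponification of a vinylogous ester), the only productive site because every quinone carbon is substituted; the hydroxyquinone anions formed resist further attack and the aryl methyl ether of the chain is inert to base.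

Compound list
1 | 2,4-dimethoxy-3-methylbenzaldehyde | COc1ccc(C=O)c(OC)c1C | starting material
2 | 2,4-dimethoxy-3-methylphenyl formate | COc1ccc(OC=O)c(OC)c1C | intermediate (not isolated)
3 | 2,4-dimethoxy-3-methylphenol | COc1ccc(O)c(OC)c1C | intermediate
4 | 2-hydroxy-3,5-dimethoxy-4-methylbenzaldehyde | COc1cc(C=O)c(O)c(OC)c1C | intermediate
5 | 2,3,5-trimethoxy-4-methylbenzaldehyde | COc1cc(C=O)c(OC)c(OC)c1C | intermediate
6 | 2-bromo-3,5,6-trimethoxy-4-methylbenzaldehyde | COc1c(Br)c(C=O)c(OC)c(OC)c1C | intermediate
7 | 3,3′,4,4′,6,6′-hexamethoxy-5,5′-dimethylbiphenyl-2,2′-dicarbaldehyde (racemic axis) | COc1c(C)c(OC)c(OC)c(C=O)c1-c1c(OC)c(C)c(OC)c(OC)c1C=O | intermediate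
8 | 2,2′-bis(hydroxymethyl)-3,3′,4,4′,6,6′-hexamethoxy-5,5′-dimethylbiphenyl | COc1c(C)c(OC)c(OC)c(CO)c1-c1c(OC)c(C)c(OC)c(OC)c1CO | intermediate
9 | 2,2′-bis(bromomethyl)-3,3′,4,4′,6,6′-hexamethoxy-5,5′-dimethylbiphenyl | COc1c(C)c(OC)c(OC)c(CBr)c1-c1c(OC)c(C)c(OC)c(OC)c1CBr | intermediate
10 | 1,3,4,8,9,11-hexamethoxy-2,10-dimethyl-5,7-dihydrodibenzo[c,e]thiepine | COc1c(C)c(OC)c(OC)c2c1-c1c(OC)c(C)c(OC)c(OC)c1CSC2 | intermediate
11 | 1,3,4,8,9,11-hexamethoxy-2,10-dimethyl-5,7-dihydrodibenzo[c,e]thiepine 6,6-dioxide (racemic axis) | COc1c(C)c(OC)c(OC)c2c1-c1c(OC)c(C)c(OC)c(OC)c1CS(=O)(=O)C2 | intermediate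
12 | 2-methoxybenzyl bromide | COc1ccccc1CBr | starting material
13 | benzyl bromide | BrCc1ccccc1 | starting material
14 | 1,3,4,8,9,11-hexamethoxy-5-(2-methoxybenzyl)-2,10-dimethyl-5,7-dihydrodibenzo[c,e]thiepine 6,6-dioxide (racemic, diastereomers) | COc1c(C)c(OC)c(OC)c2c1-c1c(OC)c(C)c(OC)c(OC)c1CS(=O)(=O)C2Cc1ccccc1OC | intermediate (not isolated)
15 | 7-benzyl-1,3,4,8,9,11-hexamethoxy-5-(2-methoxybenzyl)-2,10-dimethyl-5,7-dihydrodibenzo[c,e]thiepine 6,6-dioxide (racemic, all diastereomers) | COc1c(C)c(OC)c(OC)c2c1-c1c(OC)c(C)c(OC)c(OC)c1C(Cc1ccccc1)S(=O)(=O)C2Cc1ccccc1OC | intermediate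
16 | 3,3′,4,4′,6,6′-hexamethoxy-2-[2-(2-methoxyphenyl)ethyl]-5,5′-dimethyl-2′-(2-phenylethyl)biphenyl | COc1ccccc1CCc1c(OC)c(OC)c(C)c(OC)c1-c1c(OC)c(C)c(OC)c(OC)c1CCc1ccccc1 | intermediate
17 | bis(2-methoxy-3-methyl-1,4-benzoquinone) carrying both chains | COc1ccccc1CCC1=C(C2=C(CCc3ccccc3)C(=O)C(OC)=C(C)C2=O)C(=O)C(C)=C(OC)C1=O | intermediate
18 | CNP0202346.0 | COc1ccccc1CCC1=C(C2=C(CCc3ccccc3)C(=O)C(O)=C(C)C2=O)C(=O)C(C)=C(O)C1=O | target

Total step count: 13. Longest linear sequence: 13 steps (1 to 18); 12 and 13 enter as purchased reagents.

Steps most likely to fail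

Step 10. Proton transfer between 14 and not yet alkylated carbanion during the first alkylation could blur the order of addition and attach the same benzyl group twice. A second metalation at the already substituted carbon could lead to geminal dialkylation. The fallback gives up the sulfone bridge; it sets out from dialdehyde 7 and returns at 16, skipping steps 6 to 11. One equivalent of the anion of diethyl (2-methoxybenzyl)phosphonate (NaH, THF, 0 °C) is added to 7 in a Horner–Wadsworth–Emmons olefination to give the (E)-stilbene monoaldehyde F1, with unreacted 7 recovered and recycled. The remaining aldehyde is olefinated in the same way with diethyl benzylphosphonate to give the bis-(E)-stilbene F2. H2 over Pd/C in EtOAc then saturates both alkenes to 16.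

Step 11. Hydrogenolysis could stall after the first C–S scission, or be slowed because two hexasubstituted arenes shield sulfur from the nickel surface. On hydrogen-poor nickel the two benzylic radicals could recombine with ring contraction. The fallback sets out from 15 and returns at 16. The sulfone is first deoxygenated with LiAlH4–TiCl4 (THF, −78 °C to rt) to the dibenzylated cyclic sulfide F3. This dibenzylic sulfide is the classical and much more willing substrate for Raney Ni desulfurisation in refluxing EtOH.

Step 5. Hydrodebromination and thermal loss of the formyl group could compete with the slow coupling at a carbon flanked on both sides. The fallback sets out from 6 and returns at 7, replacing the copper-mediated reductive coupling by a cross-coupling. Half of 6 is converted by Miyaura borylation (B2pin2, PdCl2(dppf), KOAc, dioxane, 90 °C) into the pinacol boronate F4. F4 is then joined to the other half of 6 by Suzuki–Miyaura coupling (Pd(OAc)2, SPhos, K3PO4, toluene–H2O, 100 °C), a ligand system established for tetra-ortho-substituted biaryls.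

Further compounds
F1 | step 10 | 3,3′,4,4′,6,6′-hexamethoxy-2′-[(E)-2-(2-methoxyphenyl)ethenyl]-5,5′-dimethylbiphenyl-2-carbaldehyde | COc1ccccc1/C=C/c1c(OC)c(OC)c(C)c(OC)c1-c1c(OC)c(C)c(OC)c(OC)c1C=O
F2 | step 10 | 3,3′,4,4′,6,6′-hexamethoxy-2-[(E)-2-(2-methoxyphenyl)ethenyl]-5,5′-dimethyl-2′-[(E)-2-phenylethenyl]biphenyl | COc1ccccc1/C=C/c1c(OC)c(OC)c(C)c(OC)c1-c1c(OC)c(C)c(OC)c(OC)c1/C=C/c1ccccc1
F3 | step 11 | 7-benzyl-1,3,4,8,9,11-hexamethoxy-5-(2-methoxybenzyl)-2,10-dimethyl-5,7-dihydrodibenzo[c,e]thiepine (racemic, all diastereomers) | COc1c(C)c(OC)c(OC)c2c1-c1c(OC)c(C)c(OC)c(OC)c1C(Cc1ccccc1)SC2Cc1ccccc1OC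
F4 | step 5 | 2,3,5-trimethoxy-4-methyl-6-(4,4,5,5-tetramethyl-1,3,2-dioxaborolan-2-yl)benzaldehyde | COc1c(B2OC(C)(C)C(C)(C)O2)c(C=O)c(OC)c(OC)c1C
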